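**Plan**

- Retrosynthesis: the two ring-B hydroxyls are masked as a diphenylmethylene ketal, the aryl C6–OMe and C8–OMe bonds are cut back to a 6,8-dibromide, then the two C–Br bonds, the 7-O–CH3 bond and the ketal are removed, which leads to luteolin.
- Enabling feature: in flavone numbering (O1, C2, C3, C4=O, C4a, C5–C8, C8a), ring A of a 5,7-dioxygenated flavone is a phloroglucinol-type ring. Its only C–H carbons, C6 and C8, are each ortho or para to the oxygens on C5, C7 and C8a, so both can be brominated and both C–Br bonds exchanged for C–OMe in one late copper-mediated operation.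
- Forward: no ring of the target is built; rings A, B and C and all fifteen skeletal carbons come from luteolin. Ring B is ketalized, the 7-hydroxyl methylated, C6 and C8 brominated, both bromides replaced by methoxide, and the ketal hydrolysed.
- Stereochemistry: the target is achiral, with no stereocentre and no stereogenic double bond, so nothing has to be controlled.

Key step: step 4

Assumption: in the two twofold substitutions (steps 3 and 4) the order in which C6 and C8 react does not change the outcome; the intermediate named is the one expected to form first.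

**Route**

Step 1
Reactants: 1 luteolin; 2 dichlorodiphenylmethane
Product: 3 2-(2,2-diphenyl-1,3-benzodioxol-5-yl)-5,7-dihydroxy-4H-chromen-4-one (luteolin 3′,4′-O-diphenylmethylene ketal)
Conditions: Ph2CCl2 (1.5 equiv), Ph2O, 175 °C, 30–45 min, N2 sweep; precipitation with hexane
Reagents that add atoms: dichlorodiphenylmethane, ClC(Cl)(c1ccccc1)c1ccccc1
Why: Thermal ketalization of a catechol with a gem-dichloride (two O-alkylations with loss of HCl) is the standard way to mask ring B of catechol flavonoids, since only the vicinal 3′,4′-diol can close the five-membered 1,3-benzodioxole and any chlorodiphenylmethyl ether formed at the 7-hydroxyl reverts on aqueous work-up.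

Step 2
Reactants: 3 2-(2,2-diphenyl-1,3-benzodioxol-5-yl)-5,7-dihydroxy-4H-chromen-4-one; 4 iodomethane
Product: 5 2-(2,2-diphenyl-1,3-benzodioxol-5-yl)-5-hydroxy-7-methoxy-4H-chromen-4-one
Conditions: MeI (1.1 equiv), K2CO3 (1.2 equiv), DMF, rt
Reagents that add atoms: iodomethane, CI
Why: Williamson etherification should stop at the 7-methyl ether, because K2CO3 deprotonates the vinylogously acidic 7-hydroxyl for SN2 methylation while the 5-hydroxyl is held in a hydrogen bond to the C4 carbonyl and reacts only under forcing conditions.

Step 3
Reactants: 5 2-(2,2-diphenyl-1,3-benzodioxol-5-yl)-5-hydroxy-7-methoxy-4H-chromen-4-one; 6 N-bromosuccinimide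
Product: 8 6,8-dibromo-2-(2,2-diphenyl-1,3-benzodioxol-5-yl)-5-hydroxy-7-methoxy-4H-chromen-4-one, via the 8-monobromide 7 (not isolated)
Conditions: NBS (2.1 equiv), DMF, 0 °C to rt, dark
Reagents that add atoms: N-bromosuccinimide, O=C1CCC(=O)N1Br
Why: Electrophilic aromatic bromination should take C8 (para to the 5-hydroxyl) and then C6, the only C–H carbons of ring A and each ortho or para to all three ring-A oxygens, well ahead of C3 of the pyranone and of the benzodioxole ring B, which is conjugated to the electron-poor C2, and the ketal tolerates these neutral conditions.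

Step 4
Reactants: 8 6,8-dibromo-2-(2,2-diphenyl-1,3-benzodioxol-5-yl)-5-hydroxy-7-methoxy-4H-chromen-4-one; 9 sodium methoxide
Product: 11 2-(2,2-diphenyl-1,3-benzodioxol-5-yl)-5-hydroxy-6,7,8-trimethoxy-4H-chromen-4-one, via the 8-bromo-6-methoxy flavone 10 (not isolated)
Conditions: NaOMe (8 equiv, 25 wt% in MeOH), CuBr (0.4 equiv), DMF–MeOH, 110 °C, argon; then cold aq. citric acid
Reagents that add atoms: sodium methoxide, C[O-].[Na+]
Why: NaOMe and CuBr should form the cuprate Na[Cu(OMe)2] of monovalent copper, which activates each aryl C–Br bond (oxidative addition to a transient species [ArCuBr(OMe)2]− of trivalent copper, or a concerted four-centre substitution) and releases the aryl methyl ether by reductive elimination, first at C6 beside the coordinating 5-oxide (compound 10) and then at C8. The closest known reaction type is the Ullmann-type methoxylation of aryl bromides with NaOMe and a salt of monovalent copper in DMF–methanol, as practised on ortho-bromophenols and on 6- and 8-halogenated 5-hydroxyflavones. No ring is closed and no stereocentre is formed; two aryl C–O bonds are made. The selectivity needed is substitution over hydrodebromination and over cleavage of the pyranone; dry, concentrated methoxide in excess under argon favours substitution, and the 5-oxide formed at once lowers the electrophilicity of C2. If methoxide does open the pyranone, closure through either of the two ortho oxygens returns the same flavone, since C6 and C8 carry identical substituents on either side of C7, and both possible mono-substituted intermediates converge on 11. The positions of the new oxygens are fixed by the bromines, and the ketal and the aryl methyl ethers are inert to methoxide.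

Step 5
Reactants: 11 2-(2,2-diphenyl-1,3-benzodioxol-5-yl)-5-hydroxy-6,7,8-trimethoxy-4H-chromen-4-one
Product: 12 sideritiflavone, 2-(3,4-dihydroxyphenyl)-5-hydroxy-6,7,8-trimethoxy-4H-chromen-4-one
Conditions: AcOH–H2O (4:1), reflux, 2–4 h
Reagents that add atoms: none
Why: Acid-catalysed ketal hydrolysis should proceed through the diphenyl-stabilised oxocarbenium ion, which water captures to release the catechol and benzophenone, while the aryl methyl ethers, the chelated 5-hydroxyl and the flavone core are untouched by hot aqueous acetic acid.

**Compound list**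

1 | luteolin, 2-(3,4-dihydroxyphenyl)-5,7-dihydroxy-4H-chromen-4-one | O=c1cc(-c2ccc(O)c(O)c2)oc2cc(O)cc(O)c12 | starting material
2 | dichlorodiphenylmethane | ClC(Cl)(c1ccccc1)c1ccccc1 | starting material
3 | 2-(2,2-diphenyl-1,3-benzodioxol-5-yl)-5,7-dihydroxy-4H-chromen-4-one | O=c1cc(-c2ccc3OC(c4ccccc4)(c4ccccc4)Oc3c2)oc2cc(O)cc(O)c12 | intermediate
4 | iodomethane | CI | starting material
5 | 2-(2,2-diphenyl-1,3-benzodioxol-5-yl)-5-hydroxy-7-methoxy-4H-chromen-4-one | COc1cc(O)c2c(=O)cc(-c3ccc4OC(c5ccccc5)(c5ccccc5)Oc4c3)oc2c1 | intermediate
6 | N-bromosuccinimide | O=C1CCC(=O)N1Br | starting material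
7 | 8-bromo-2-(2,2-diphenyl-1,3-benzodioxol-5-yl)-5-hydroxy-7-methoxy-4H-chromen-4-one (formed in the flask in step 3, not isolated) | COc1cc(O)c2c(=O)cc(-c3ccc4OC(c5ccccc5)(c5ccccc5)Oc4c3)oc2c1Br | intermediate
8 | 6,8-dibromo-2-(2,2-diphenyl-1,3-benzodioxol-5-yl)-5-hydroxy-7-methoxy-4H-chromen-4-one | COc1c(Br)c(O)c2c(=O)cc(-c3ccc4OC(c5ccccc5)(c5ccccc5)Oc4c3)oc2c1Br | intermediate
9 | sodium methoxide | C[O-].[Na+] | starting material
10 | 8-bromo-2-(2,2-diphenyl-1,3-benzodioxol-5-yl)-5-hydroxy-6,7-dimethoxy-4H-chromen-4-one (formed in the flask in step 4, not isolated) | COc1c(OC)c(O)c2c(=O)cc(-c3ccc4OC(c5ccccc5)(c5ccccc5)Oc4c3)oc2c1Br | intermediate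
11 | 2-(2,2-diphenyl-1,3-benzodioxol-5-yl)-5-hydroxy-6,7,8-trimethoxy-4H-chromen-4-one | COc1c(OC)c(O)c2c(=O)cc(-c3ccc4OC(c5ccccc5)(c5ccccc5)Oc4c3)oc2c1OC | intermediate
12 | sideritiflavone, 2-(3,4-dihydroxyphenyl)-5-hydroxy-6,7,8-trimethoxy-4H-chromen-4-one | COc1c(OC)c(O)c2c(=O)cc(-c3ccc(O)c(O)c3)oc2c1OC | target

**Step count and risks**

Total step count: 5. Longest linear sequence: 5 steps (1 → 3 → 5 → 8 → 11 → 12).

Steps most likely to fail:

Step 4. Reduction of the C–Br bonds by CuH, which can arise when copper-bound methoxide loses a β-hydride, may outrun substitution at the second, less assisted bromide; prolonged heating in methoxide may also degrade the pyranone. The fallback sets out from compound 3 and inverts the order of O-methylation and C–O coupling. NBS (2.1 equiv, DMF, 0 °C) should dibrominate the free 5,7-diol to 6,8-dibromo-2-(2,2-diphenyl-1,3-benzodioxol-5-yl)-5,7-dihydroxy-4H-chromen-4-one F1. Under NaOMe and CuBr in DMF–methanol, F1 reacts as a 5,7-dioxide: the 7-oxide flanks both bromines and can hold copper at each site (the ortho-bromophenoxide case), and the doubly charged chromenone resists attack by methoxide. This should give 2-(2,2-diphenyl-1,3-benzodioxol-5-yl)-5,7-dihydroxy-6,8-dimethoxy-4H-chromen-4-one F2. Iodomethane (1.05 equiv) with K2CO3 in DMF would then methylate the non-chelated 7-hydroxyl, and the sequence comes back to the route at compound 11.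

Step 3. Site selectivity may erode: after the first bromine enters, the second bromination slows, and the reagent may stall at the monobromide or turn to C3 or ring B. The fallback sets out from compound 5 and changes the halogen handle. N-Iodosuccinimide (2.2 equiv, DMF, rt), a weaker electrophile that discriminates more sharply in favour of ring A, should give 2-(2,2-diphenyl-1,3-benzodioxol-5-yl)-5-hydroxy-6,8-diiodo-7-methoxy-4H-chromen-4-one F3. Its C–I bonds enter the copper-mediated exchange more readily than C–Br bonds, so treatment with NaOMe and CuBr in DMF–methanol bypasses compound 8 and comes back to the route at compound 11.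

Step 2. Alkylation may not stop at the 7-oxygen: with base and electrophile present, the chelated 5-hydroxyl and the nucleophilic C6 and C8 of the phenoxide can also be methylated. The fallback sets out from compound 3 and forms the ether by Mitsunobu reaction with methanol (MeOH, PPh3, diisopropyl azodicarboxylate, THF, 0 °C to rt). No free phenoxide is generated, and only the more acidic, non-hydrogen-bonded 7-hydroxyl protonates the betaine and is O-methylated. It comes back to the route at compound 5 and makes no new compound.

Steps 1 and 5 are the standard installation and removal of a catechol diphenylmethylene ketal and are judged less exposed.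

**Further compounds**

F1 | step 4 | 6,8-dibromo-2-(2,2-diphenyl-1,3-benzodioxol-5-yl)-5,7-dihydroxy-4H-chromen-4-one | Oc1c(Br)c(O)c2c(=O)cc(-c3ccc4OC(c5ccccc5)(c5ccccc5)Oc4c3)oc2c1Br
F2 | step 4 | 2-(2,2-diphenyl-1,3-benzodioxol-5-yl)-5,7-dihydroxy-6,8-dimethoxy-4H-chromen-4-one | Oc1c(OC)c(O)c2c(=O)cc(-c3ccc4OC(c5ccccc5)(c5ccccc5)Oc4c3)oc2c1OC
F3 | step 3 | 2-(2,2-diphenyl-1,3-benzodioxol-5-yl)-5-hydroxy-6,8-diiodo-7-methoxy-4H-chromen-4-one | COc1c(I)c(O)c2c(=O)cc(-c3ccc4OC(c5ccccc5)(c5ccccc5)Oc4c3)oc2c1I
F0 | step 2 | none | none
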